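**Strategy.** The synthesis rests on cutting ring A at C8–C8a. C5, C6, C7 and C8, each with its oxygen, are traced back to the four carbons of dimethyl squarate. C4a and C8a are the C3=C2 alkene of a preformed 6-aryl-4-pyranone (rings C and B). The feature exploited is the unbroken run of oxygenated carbons C5–C8 in ring A, with the para pair O5/O8 framing the C6 and C7 methoxy groups. One thermolysis turns the cyclobutenone into the aromatic 5,8-dihydroxy-6,7-dimethoxy ring A, forming C8–C8a and completing the flavone. Its precursor is a 4-hydroxy-2,3-dimethoxycyclobutenone whose carbinol carbon bears C3 of the pyranone, made from a regiodefined iodopyranone.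

Key step: step 6

**Remarks on the chemistry**
- Iodine is put on the four-carbon enone before the pyranone exists, so it can only end up at the future C4a. Iodinating a finished 2-aryl-4-pyranone would have to tell C5 from C3 and from the electron-rich ring B.
- The carbinol OH of 12 is left free on purpose. It steers the ring opening, pre-organises the triene by hydrogen bonding, and emerges as the chelated C5–OH that distinguishes the two phenols in step 7.
- Numbering: in 9 (a 2-aryl-4-pyranone) C5 and C6 are the future C4a and C8a. In the substituent names of 11–13 the same atoms are C3 and C2.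
- Assumption: 6–8 are drawn with the acyl group trans to OMe, as in 5 (descriptor Z). This geometry is lost on ring closure and has no consequence.
- The target has no stereocentre. Compound 12 is racemic, and its one centre disappears in step 6.

**Step 1**
Reactants: 1 3-hydroxy-4-methoxybenzoic acid
Product: 3 3-benzyloxy-4-methoxybenzoic acid, via benzyl ester 2 (not isolated)
Conditions: BnBr (2.3 equiv), K2CO3 (2.5 equiv), DMF, 60 °C; work-up; crude ester, NaOH (2 M aq), MeOH–THF, 60 °C; HCl to pH 2
Reagents that add atoms: benzyl bromide BrCc1ccccc1; sodium hydroxide [Na+].[OH-] (oxygen of the liberated carboxyl group)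
Why: Williamson O-benzylation of the phenoxide (the carboxylate is benzylated as well) followed by saponification of the labile benzyl ester leaves only the aryl benzyl ether, which is stable to base and organometallics and masks the 3'-OH until the last step.

**Step 2**
Reactants: 3 3-benzyloxy-4-methoxybenzoic acid
Product: 4 3-benzyloxy-4-methoxybenzoyl chloride
Conditions: (COCl)2 (1.3 equiv), DMF (cat.), CH2Cl2, 0 °C to rt; concentrate, use crude
Reagents that add atoms: oxalyl chloride O=C(Cl)C(=O)Cl
Why: DMF-catalysed acid chloride formation through a Vilsmeier-type chloroiminium salt is mild enough for the benzyl and methyl ethers and gives only gaseous by-products, so crude 4 can be used directly.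

**Step 3**
Reactants: 5 (E)-4-methoxybut-3-en-2-one
Product: 6 (Z)-3-iodo-4-methoxybut-3-en-2-one
Conditions: NIS (1.1 equiv), TFA (5 mol %), MeCN, 0 °C to rt, dark
Reagents that add atoms: N-iodosuccinimide O=C1CCC(=O)N1I
Why: This is an electrophilic α-iodination of a vinylogous ester, in which C3 is the only nucleophilic vinylic carbon of the push-pull alkene and attack on iodine gives an oxocarbenium ion that loses the C3 proton, so the halogen marking the future C4a is fixed before any ring or electron-rich arene is present.

**Step 4**
Reactants: 6 (Z)-3-iodo-4-methoxybut-3-en-2-one; 4 3-benzyloxy-4-methoxybenzoyl chloride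
Product: 9 2-(3-benzyloxy-4-methoxyphenyl)-5-iodo-4H-pyran-4-one, via lithium dienolate 7 (not isolated), via iodo diketone 8 (not isolated)
Conditions: 6 (2.0 equiv), LiN(SiMe3)2 (2.0 equiv), THF, −78 °C; 4 (1.0 equiv), −78 to −20 °C; aq NH4Cl; crude 8, TFA (0.5 equiv), CH2Cl2, rt
Reagents that add atoms: none
Why: Claisen-type C-acylation of the kinetic cross-conjugated lithium enolate by the aroyl chloride (the second equivalent of 7 deprotonates the more acidic product), followed by acid-catalysed oxa-Michael addition–elimination of the enol oxygen at the methoxy-bearing carbon, is the established 4-pyranone synthesis from 4-methoxybutenones, and the vinylic iodine, inert to the amide base, can only end up at C5.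

**Step 5**
Reactants: 9 2-(3-benzyloxy-4-methoxyphenyl)-5-iodo-4H-pyran-4-one; 10 dimethyl squarate
Product: 12 racemic 4-hydroxy-2,3-dimethoxy-4-[6-(3-benzyloxy-4-methoxyphenyl)-4-oxo-4H-pyran-3-yl]cyclobut-2-en-1-one, via pyranonylmagnesium chloride 11 (not isolated)
Conditions: iPrMgCl·LiCl (1.05 equiv), THF, −60 °C; cannulate into 10 (1.5 equiv), THF, −78 °C; aq NH4Cl at −78 °C; no acid wash, keep cold, use promptly
Reagents that add atoms: none
Why: Iodine–magnesium exchange at an sp2 C–I bond activated and chelated by the neighbouring carbonyl outruns carbonyl addition at low temperature, and the alkenyl Grignard reagent then undergoes 1,2-addition to one of the two equivalent carbonyls of the symmetric squarate, so no regiochemical issue arises; the carbinol stereocentre forms without control (racemate) and is erased in step 6.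

**Step 6**
Reactants: 12 racemic 4-hydroxy-2,3-dimethoxy-4-[6-(3-benzyloxy-4-methoxyphenyl)-4-oxo-4H-pyran-3-yl]cyclobut-2-en-1-one
Product: 15 3'-benzyloxy-5,8-dihydroxy-4',6,7-trimethoxyflavone, via dienylketene 13 (not isolated), via cyclohexadienone 14 (not isolated)
Conditions: degassed toluene (0.01 M), 110 °C, Ar; cool and concentrate under Ar
Reagents that add atoms: none
Why: On heating, the four-membered ring undergoes conrotatory 4π electrocyclic opening at its C1–C4 σ-bond, and the resulting dienylketene 13 has the ketene carbon as future C8 and ends in the pyranone alkene (future C4a=C8a). Ring A closes by a disrotatory 6π electrocyclisation that joins C8 to C8a to give dienone 14, after which the hydrogen on C8a moves to the C8 oxygen and aromatisation makes the sequence irreversible. The reaction type is the Moore rearrangement of 4-alkenyl- and 4-(hetero)aryl-4-hydroxycyclobutenones derived from squarate esters, applied here to a pyranone alkene. The selectivity needed is torquoselectivity: the donor hydroxyl on the carbinol carbon rotates outward, which forces the pyranonyl group inward and cis to the ketene, whereas inward rotation of OH would drain material to a butenolide. The O–H···O=C4 hydrogen bond holds the C6=C5–C4a=C8a diene s-cis, only C8a lies within bonding distance of the ketene carbon, and its hydrogen permits enolisation, so a single regioisomer with C5–OH peri to C4=O should result. No stereocentre survives, because the carbinol centre of 12 becomes sp2 C5 and the transient C8a centre of 14 is erased on enolisation.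

**Step 7**
Reactants: 15 3'-benzyloxy-5,8-dihydroxy-4',6,7-trimethoxyflavone
Product: 16 3'-benzyloxy-5-hydroxy-4',6,7,8-tetramethoxyflavone
Conditions: MeI (1.1 equiv), K2CO3 (1.1 equiv), degassed acetone, 40 °C, Ar
Reagents that add atoms: iodomethane CI
Why: This is a chemoselective Williamson O-methylation in which the C5 hydroxyl, tied up in a six-membered hydrogen bond to the C4 carbonyl, is less acidic and poorly nucleophilic, so one equivalent of weak base and MeI should engage only the free C8 phenol, as is standard for 5-hydroxyflavones.

**Step 8**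
Reactants: 16 3'-benzyloxy-5-hydroxy-4',6,7,8-tetramethoxyflavone
Product: 17 Gardenin D (3',5-dihydroxy-4',6,7,8-tetramethoxyflavone)
Conditions: H2 (1 atm), Pd/C (10 wt % Pd on carbon), EtOAc–MeOH, rt
Reagents that add atoms: none
Why: Catalytic hydrogenolysis of the benzylic C–O bond proceeds at ambient pressure and temperature, conditions under which the conjugated C2=C3 alkene, the carbonyl group and the aryl methyl ethers of a flavone are left untouched.

**Compound list**
1 | 3-hydroxy-4-methoxybenzoic acid (isovanillic acid) | COc1ccc(C(=O)O)cc1O | starting material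
2 | benzyl 3-benzyloxy-4-methoxybenzoate | COc1ccc(C(=O)OCc2ccccc2)cc1OCc1ccccc1 | intermediate
3 | 3-benzyloxy-4-methoxybenzoic acid | COc1ccc(C(=O)O)cc1OCc1ccccc1 | intermediate
4 | 3-benzyloxy-4-methoxybenzoyl chloride | COc1ccc(C(Cl)=O)cc1OCc1ccccc1 | intermediate
5 | (E)-4-methoxybut-3-en-2-one | CO/C=C/C(C)=O | starting material
6 | (Z)-3-iodo-4-methoxybut-3-en-2-one | CO/C=C(\I)C(C)=O | intermediate
7 | lithium (3Z)-3-iodo-4-methoxybuta-1,3-dien-2-olate | [Li]OC(=C)/C(I)=C/OC | intermediate
8 | (Z)-1-(3-benzyloxy-4-methoxyphenyl)-4-iodo-5-methoxypent-4-ene-1,3-dione | COc1ccc(C(=O)CC(=O)/C(I)=C/OC)cc1OCc1ccccc1 | intermediate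
9 | 2-(3-benzyloxy-4-methoxyphenyl)-5-iodo-4H-pyran-4-one | COc1ccc(-c2cc(=O)c(I)co2)cc1OCc1ccccc1 | intermediate
10 | dimethyl squarate (3,4-dimethoxycyclobut-3-ene-1,2-dione) | COC1=C(OC)C(=O)C1=O | starting material
11 | [6-(3-benzyloxy-4-methoxyphenyl)-4-oxo-4H-pyran-3-yl]magnesium chloride (LiCl complex) | COc1ccc(-c2cc(=O)c([Mg]Cl)co2)cc1OCc1ccccc1 | intermediate
12 | racemic 4-hydroxy-2,3-dimethoxy-4-[6-(3-benzyloxy-4-methoxyphenyl)-4-oxo-4H-pyran-3-yl]cyclobut-2-en-1-one | COC1=C(OC)C(O)(c2coc(-c3ccc(OC)c(OCc4ccccc4)c3)cc2=O)C1=O | intermediate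
13 | (Z)-4-[6-(3-benzyloxy-4-methoxyphenyl)-4-oxo-4H-pyran-3-yl]-4-hydroxy-2,3-dimethoxybuta-1,3-dien-1-one (pyranonyl cis to the ketene arm) | COC(=C=O)/C(OC)=C(/O)c1coc(-c2ccc(OC)c(OCc3ccccc3)c2)cc1=O | intermediate
14 | racemic 2-(3-benzyloxy-4-methoxyphenyl)-5-hydroxy-6,7-dimethoxy-4H-chromene-4,8(8aH)-dione | COC1=C(OC)C(=O)C2OC(c3ccc(OC)c(OCc4ccccc4)c3)=CC(=O)C2=C1O | intermediate
15 | 3'-benzyloxy-5,8-dihydroxy-4',6,7-trimethoxyflavone | COc1ccc(-c2cc(=O)c3c(O)c(OC)c(OC)c(O)c3o2)cc1OCc1ccccc1 | intermediate
16 | 3'-benzyloxy-5-hydroxy-4',6,7,8-tetramethoxyflavone | COc1ccc(-c2cc(=O)c3c(O)c(OC)c(OC)c(OC)c3o2)cc1OCc1ccccc1 | intermediate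
17 | Gardenin D | COc1ccc(-c2cc(=O)c3c(O)c(OC)c(OC)c(OC)c3o2)cc1O | target

**Total step count:** 8.
**Longest linear sequence:** 7 (steps 1, 2, 4, 5, 6, 7, 8; step 3 lies on the short branch).

**Steps most likely to fail**

*Step 6.*
- What may go wrong: C8a is an electron-poor alkene terminus, so ring closure may be slow relative to the reversible ring opening. The minor inward rotation of the hydroxyl group could then leak to a lactone. The ketene could also be captured by phenolic product, or the hydroquinone could be oxidised in the hot solution.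
- Fallback (from 12, back at 16): the carbinol is capped, so the two ring A oxygens are differentiated by a protecting group rather than by chelation.
- Et3SiOTf and 2,6-lutidine in CH2Cl2 (−78 to 0 °C) should give racemic 2,3-dimethoxy-4-(triethylsilyloxy)-4-[6-(3-benzyloxy-4-methoxyphenyl)-4-oxo-4H-pyran-3-yl]cyclobut-2-en-1-one F1.
- With no free OH, lactonisation is impossible, and the only exit from the opening/closing equilibrium is the electrocyclisation. Harder heating (degassed p-xylene, 138 °C) is therefore tolerated and should give 3'-benzyloxy-8-hydroxy-4',6,7-trimethoxy-5-(triethylsilyloxy)flavone F2. This mono-protected hydroquinone has a single free phenol and is far less prone to oxidation.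
- MeI and K2CO3 in acetone should then give 3'-benzyloxy-4',6,7,8-tetramethoxy-5-(triethylsilyloxy)flavone F3.
- Dilute HCl in aqueous MeOH removes the silyl group and delivers 16.

*Step 5.*
- What may go wrong: in 11 magnesium sits anti to the ring oxygen across the C5=C6 bond, so β-elimination with opening of the pyranone can outrun the addition. Attack of iPrMgCl at C6 or C4 of 9 and opening of the adduct alkoxide on warming are further drains.
- Fallback (from 9, back at 12): the polar Grignard reagent is replaced by an organozinc made by oxidative insertion.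
- Zn dust and LiCl in THF at 25 °C should convert 9 into [6-(3-benzyloxy-4-methoxyphenyl)-4-oxo-4H-pyran-3-yl]zinc iodide F4. Its covalent C–Zn bond does not eliminate and tolerates the pyranone carbonyl at room temperature.
- MgCl2 (1 equiv), acting as a Lewis acid on the squarate carbonyl, promotes the 1,2-addition to 10 (THF, 0 °C to rt), and a buffered NH4Cl quench gives 12.

*Step 4.*
- What may go wrong: O-acylation or self-condensation of the hindered iodo dienolate, or protodeiodination during the acidic ring closure.
- Fallback (from 4 and 5, back at 9): the pyranone is built first and iodinated afterwards.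
- Compound 5 with LiN(SiMe3)2 (THF, −78 °C) gives lithium (E)-4-methoxybuta-1,3-dien-2-olate F5.
- Acylation by 4 gives (E)-1-(3-benzyloxy-4-methoxyphenyl)-5-methoxypent-4-ene-1,3-dione F6.
- TFA in CH2Cl2 closes this to 2-(3-benzyloxy-4-methoxyphenyl)-4H-pyran-4-one F7.
- Iodination is then run under nucleophile-assisted conditions (I2, pyridine–CH2Cl2, rt). Pyridine adds reversibly to the unsubstituted C6, the dienolate is iodinated at C5, and pyridine is expelled.
- C3 is bypassed because its β-carbon C2 carries the aryl group, and I2/pyridine is too weak an electrophile for ring B. Compound 9 should therefore result.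

**Further compounds**
F1 | step 6 | racemic 2,3-dimethoxy-4-(triethylsilyloxy)-4-[6-(3-benzyloxy-4-methoxyphenyl)-4-oxo-4H-pyran-3-yl]cyclobut-2-en-1-one | COC1=C(OC)C(O[Si](CC)(CC)CC)(c2coc(-c3ccc(OC)c(OCc4ccccc4)c3)cc2=O)C1=O
F2 | step 6 | 3'-benzyloxy-8-hydroxy-4',6,7-trimethoxy-5-(triethylsilyloxy)flavone | COc1ccc(-c2cc(=O)c3c(O[Si](CC)(CC)CC)c(OC)c(OC)c(O)c3o2)cc1OCc1ccccc1
F3 | step 6 | 3'-benzyloxy-4',6,7,8-tetramethoxy-5-(triethylsilyloxy)flavone | COc1ccc(-c2cc(=O)c3c(O[Si](CC)(CC)CC)c(OC)c(OC)c(OC)c3o2)cc1OCc1ccccc1
F4 | step 5 | [6-(3-benzyloxy-4-methoxyphenyl)-4-oxo-4H-pyran-3-yl]zinc iodide | COc1ccc(-c2cc(=O)c([Zn]I)co2)cc1OCc1ccccc1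
F5 | step 4 | lithium (E)-4-methoxybuta-1,3-dien-2-olate | [Li]OC(=C)/C=C/OC
F6 | step 4 | (E)-1-(3-benzyloxy-4-methoxyphenyl)-5-methoxypent-4-ene-1,3-dione | COc1ccc(C(=O)CC(=O)/C=C/OC)cc1OCc1ccccc1
F7 | step 4 | 2-(3-benzyloxy-4-methoxyphenyl)-4H-pyran-4-one | COc1ccc(-c2cc(=O)cco2)cc1OCc1ccccc1
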